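**Product ledger.** Each molecule of either product costs one partner on the listed steps. Partner is charged on the left-handed substrate, while the conversion c counts both substrates together, so the equivalents divided by two give the partner ceiling c_max = 110%, the conversion that the partner charge can pay for. That stands above full conversion, so in this flask the substrates, not the partner, are the limiting reagent.

| flask | left-handed substrate | right-handed substrate | partner | free catalyst | precatalyst | remark | time |
|---|---|---|---|---|---|---|---|
| Tuesday's | 40 mM | 40 mM | 2.2 equiv | 0.1 mol% | 0.05 mol% | the very flask that is asked about, followed so far |  |
| flask | 40 mM | 40 mM | 2.20 equiv | 0.1 mol% | 0.05 mol% |  | 5.0 h |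

Tuesday's run (percent of the left-handed substrate and right-handed substrate together charged)

| time / min | left-handed substrate / % | right-handed substrate / % |
|---|---|---|
| 5.00 | 38.5 | 50.7 |
| 15.0 | 23.5 | 48.8 |
| 25.0 | 16.7 | 47.8 |
| 40.0 | 11.5 | 44.5 |
| 50.0 | 10.4 | 41.6 |
| 80.0 | 8.8 | 33.0 |
| 90.0 | 8.7 | 30.9 |

(readings scatter by 0.5 percentage points)

- free catalyst is single-handed; left-handed substrate and right-handed substrate are mirror images of each other, charged as a racemate, each of them at the stated concentration
- the analysis behind the earlier runs scatters by 0.5 percentage points, standard deviation
- on the list of suspects stand: partner + precatalyst -> racemization catalyst + spent reagent; partner + free catalyst + right-handed substrate -> free catalyst + right-handed product; left-handed substrate + racemization catalyst <-> right-handed substrate + racemization catalyst; free catalyst -> spent catalyst; partner + free catalyst + left-handed substrate -> free catalyst + left-handed product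
- an excess is the difference of the two amounts in percent of their sum
- an excess is below zero if the other one leads

- part of the left-handed substrate and right-handed substrate charged together that has reacted at 5.0 h
- excess of left-handed product over right-handed product in the product at 5.0 h
- excess of right-handed substrate over left-handed substrate among what is left of the two at 5.0 h

**Time ladder.** The first rung in Tuesday's run is the left-handed substrate: its first two readings put its half-life t_L near 14.0 min, while the right-handed substrate slips from 50.7% to 48.8%. Later the left-handed substrate levels out near 8.7% and the right-handed one keeps falling, which reads as racemization feeding the fast lane. That tail gives the right-handed substrate a half-life reading t_S of 93.2 min, longer than t_L. The last rung is the stretch from the last reading to 5.0 h, which holds 2.25 such half-lives. If t_S lasts and the left-handed substrate stays at its last reading, c comes to 84.8%, below the ceiling, so on this estimate partner remains.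

**The forecast.** It gives c 81%, an excess eP of left-handed product of 90% and an excess eS of right-handed substrate of 25%, reading “the resolving catalyst dying at about 0.0066/min”. Its c lies below the ladder's.

**The result.** The flask gives c 87.9%, eP 90.0% and eS 12.7%, so c lies 6.9 percentage points above the forecast. With racemization struck out, both ways, c at 5.0 h is 58.9%. The ceiling turns the conversion into a partner balance: c/c_max leaves 20.1% of the partner charge in this flask at 5.0 h.

    partner + precatalyst → racemization catalyst + spent reagent (k = 0.0213 M⁻¹ min⁻¹)
    partner + free catalyst + right-handed substrate → free catalyst + right-handed product (k = 377 M⁻² min⁻¹)
    left-handed substrate + racemization catalyst ⇌ right-handed substrate + racemization catalyst, rate k3*[racemization catalyst]*[left-handed substrate] forward; the back reaction follows from the equilibrium constant (k = 5530 M⁻¹ min⁻¹)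
    free catalyst → spent catalyst (k = 5.46 × 10⁻⁴ min⁻¹)
    partner + free catalyst + left-handed substrate → free catalyst + left-handed product (k = 17000 M⁻² min⁻¹)

**Second flask.** In a neighbour flask with the same recipe except for 0.550 equiv of partner, the ceiling falls to 27.5%, below full conversion, which makes partner the limiting reagent there. The computed neighbour reaches c 27.3% at 5.0 h, with 0.71% of its partner left.

All runs were generated by integration with made-up constants, noise included.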